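**Strategy.** The decalin is disconnected across ring A: the C1–C10 edge is treated as a dienophile and C2–C5 as a diene, joined through the four ring-B carbons C6–C9 (labdane numbering). With the angular methyl C20 raised to a formyl group and C3 carried as a silyl enol ether, an intramolecular Diels–Alder reaction of an acyclic trienal closes rings A and B at once and sets C5 and C10 from the single stereocentre C9; the cis C7=C8 bond of ring B is already in the tether. The precursor is a 2-silyloxydiene tethered to an α-substituted acrolein. The side chain is then joined by alkyne alkylboration, and the enol sulfate is made from a stereodefined alkenyllithium.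

Key step: step 8

Remarks. Labdane-type numbering is used for the bicycle: C1–C10 are the decalin carbons, C17 the methyl on C8, C20 the angular carbon on C10, C11–C12 the ethylene link, C13 the enol carbon and C14 the carbon bearing the sulfate oxygen. The target is drawn as the hydrogen sulfate; it is assumed to be handled as a salt and protonated only in the last operation, and to be kept cold because the free acid is expected to be labile. Propyne, allyl bromide, 3-[(tert-butyldimethylsilyl)oxy]propanal, 3-methylbut-3-en-2-one, 2,5-dihydroxybenzaldehyde and hepta-1,6-diyne are taken as commercial.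

**Step 1**
Reactants: 1 propyne
Product: 2 cis-1,2-bis(pinacolboryl)prop-1-ene
Conditions: B2pin2, Pt(PPh3)4 (3 mol%), DMF, 80 °C
Reagents that add atoms: bis(pinacolato)diboron, CC1(C)OB(OC1(C)C)B1OC(C)(C)C(C)(C)O1
Why: Platinum-catalysed syn-diboration of a terminal alkyne (Miyaura–Ishiyama diboration) puts both boryl groups on the same side, which later fixes the cis relationship of C6 and C9 across C7=C8.

**Step 2**
Reactants: 2 cis-1,2-bis(pinacolboryl)prop-1-ene; 3 allyl bromide
Product: 4 2-[(2E)-hexa-2,5-dien-2-yl]-4,4,5,5-tetramethyl-1,3,2-dioxaborolane (boron cis to the allylic CH2)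
Conditions: Pd(PPh3)4 (3 mol%), 3 M aq. KOH, dioxane, 25–50 °C
Reagents that add atoms: none
Why: Suzuki–Miyaura coupling of a cis-1,2-diborylalkene should occur selectively at the less hindered terminal C–B bond with retention, so the allyl group (C5–C6) ends cis to the remaining boron.

**Step 3**
Reactants: 5 3-[(tert-butyldimethylsilyl)oxy]propanal
Product: 6 ethyl (2E)-5-[(tert-butyldimethylsilyl)oxy]pent-2-enoate
Conditions: Ph3P=CHCO2Et, CH2Cl2, rt
Reagents that add atoms: ethyl (triphenylphosphoranylidene)acetate, CCOC(=O)C=P(c1ccccc1)(c1ccccc1)c1ccccc1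
Why: Wittig olefination with a stabilised ylide should give the E-enoate.

**Step 4**
Reactants: 4 dienyl boronate; 6 enoate
Product: 7 ethyl (3R,4Z)-3-{2-[(tert-butyldimethylsilyl)oxy]ethyl}-4-methylocta-4,7-dienoate
Conditions: [Rh(OH)(cod)]2 (1.5 mol%), (S)-BINAP (3.5 mol%), K3PO4, dioxane/H2O 10:1, 60 °C
Reagents that add atoms: none
Why: Rhodium/BINAP-catalysed asymmetric conjugate addition (Hayashi–Miyaura) transfers the alkenyl group with retention of its geometry, and the ligand sets the new centre (C9, 3R), (S)-BINAP being chosen by analogy with additions to E-enones, its antipode being used should the sense be opposite.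

**Step 5**
Reactants: 7 dienoate
Product: 8 (3R,4Z)-3-{2-[(tert-butyldimethylsilyl)oxy]ethyl}-4-methylocta-4,7-dienal
Conditions: DIBAL-H (1.1 equiv), CH2Cl2, −78 °C; Rochelle salt work-up
Reagents that add atoms: none
Why: DIBAL-H reduction at −78 °C should stop at the aldehyde through the stable aluminium hemiacetal.

**Step 6**
Reactants: 8 dienal; 9 3-methylbut-3-en-2-one
Product: 10 (3R,4Z,7E)-3-{2-[(tert-butyldimethylsilyl)oxy]ethyl}-4,8-dimethyl-9-oxodeca-4,7-dienal
Conditions: second-generation Hoveyda–Grubbs catalyst (5 mol%), 9 (5 equiv), CH2Cl2, 40 °C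
Reagents that add atoms: none
Why: Olefin cross-metathesis of the only monosubstituted alkene with the α-methyl enone should give the E-trisubstituted enone, the Z-trisubstituted C7=C8 bond being too hindered to take part.

**Step 7**
Reactants: 10 keto aldehyde
Product: 11 (3S,4Z,7E)-3-{2-[(tert-butyldimethylsilyl)oxy]ethyl}-4,8-dimethyl-2-methylidene-9-oxodeca-4,7-dienal
Conditions: CH2=NMe2+ I−, Et3N, CH2Cl2, rt
Reagents that add atoms: N,N-dimethylmethyleneiminium iodide (Eschenmoser's salt), C=[N+](C)C.[I-]
Why: Mannich reaction of the aldehyde with Eschenmoser's salt and loss of dimethylamine (α-methylenation) installs C1 without touching C9, which the cross-conjugated carbonyl does not acidify.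

**Step 8**
Reactants: 11 enal enone
Product: 13 Diels–Alder adduct (trans-fused octalin aldehyde), via silyloxytriene 12 (not isolated)
Conditions: TBSOTf, i-Pr2NEt, CH2Cl2, −78 → 0 °C; then PhMe, 70 °C
Reagents that add atoms: tert-butyldimethylsilyl triflate, CC(C)(C)[Si](C)(C)OS(=O)(=O)C(F)(F)F
Why: Silylation of the methyl ketone gives the 2-silyloxydiene 12, which should undergo a concerted, asynchronous normal-demand intramolecular Diels–Alder reaction in which the electron-rich terminus C2 bonds to the acrolein β-carbon C1 and C5 bonds to C10. The closest known reactions are thermal type 1 intramolecular Diels–Alder reactions of 1,7,9-decatrienes and additions of 2-silyloxydienes to 2-substituted acroleins. Ring A closes as the six-membered cycloadduct ring, and ring B closes through the same C5–C10 bond as a six-membered ring in the type 1 mode (tether from C5 to C10, both reacting π bonds exocyclic to ring B), its cis C7=C8 bond restricting the tether. C5 and C10 are set by the endo position of the formyl group, which is not in the tether, so that the tether is exo and H-5 ends anti to C20 (trans-decalin); their sense relative to C9 is set by the C9 stereocentre, whose hydrogen eclipses C10=C1 while the CH2CH2OTBS arm points away from the diene. The step needs endo and facial selectivity: the first should follow from carbonyl–diene secondary overlap with matched polarity, the second from the inside-hydrogen rotamer, against which only an A(1,2) contact between C11 and the C8 methyl works. It also needs silylation at the ketone methyl and not at the doubly allylic C6, which kinetic amine/silyl triflate conditions at low temperature should secure.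

**Step 9**
Reactants: 13 Diels–Alder adduct
Product: 14 (5R,9S,10S)-12-[(tert-butyldimethylsilyl)oxy]-3-oxo-13,14,15,16-tetranorlabd-7-en-20-al
Conditions: TASF (1.05 equiv), MeI (5 equiv), THF, −78 → −20 °C
Reagents that add atoms: iodomethane, CI
Why: Fluoride cleaves the silyl enol ether, which is far more labile than the alkyl silyl ether, to the regiodefined naked C3–C4 enolate, and iodomethane C-methylates it at C4 (regiospecific enolate alkylation) to complete the gem-dimethyl group.

**Step 10**
Reactants: 14 keto aldehyde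
Product: 15 (5S,9S,10S)-13,14,15,16-tetranorlabd-7-en-12-ol
Conditions: N2H4·H2O, KOH, diethylene glycol, 130 → 205 °C; then 1 M HCl, MeOH, rt
Reagents that add atoms: none
Why: Huang-Minlon Wolff–Kishner reduction should remove both the C3 ketone and the angular C20 aldehyde via their hydrazones, turning C20 into the methyl group, while hot base and the acidic work-up free the C12 hydroxyl.

**Step 11**
Reactants: 15 alcohol
Product: 16 (5S,9S,10S)-12-iodo-13,14,15,16-tetranorlabd-7-ene
Conditions: I2, PPh3, imidazole, CH2Cl2, 0 °C → rt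
Reagents that add atoms: iodine, II
Why: Appel-type iodination displaces the oxyphosphonium of the unhindered primary alcohol by iodide (SN2).

**Step 12**
Reactants: 17 2,5-dihydroxybenzaldehyde
Product: 18 2,5-bis[(triisopropylsilyl)oxy]benzaldehyde
Conditions: TIPSCl (2.4 equiv), imidazole, DMF, rt
Reagents that add atoms: chlorotriisopropylsilane, CC(C)[Si](Cl)(C(C)C)C(C)C
Why: Silylation of both phenols gives aryl silyl ethers that should tolerate the alkoxide and organolithium steps and leave with fluoride at the end.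

**Step 13**
Reactants: 18 aldehyde
Product: 19 {2,5-bis[(triisopropylsilyl)oxy]phenyl}methanol
Conditions: NaBH4, MeOH/THF, 0 °C
Reagents that add atoms: none
Why: Borohydride reduction of the aryl aldehyde to the benzylic alcohol.

**Step 14**
Reactants: 19 benzylic alcohol
Product: 20 2-(chloromethyl)-1,4-bis[(triisopropylsilyl)oxy]benzene
Conditions: MsCl, LiCl, 2,4,6-collidine, DMF, 0 °C
Reagents that add atoms: lithium chloride, [Li+].[Cl-]
Why: Collington–Meyers chlorination, in which the mesylate formed in the flask is displaced by chloride without acid.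

**Step 15**
Reactants: 21 hepta-1,6-diyne (3 equiv); 20 benzylic chloride
Product: 23 2-[(2E)-3-methyloct-2-en-7-yn-1-yl]-1,4-bis[(triisopropylsilyl)oxy]benzene, via alkenylalane 22 (not isolated)
Conditions: Me3Al, Cp2ZrCl2 (0.2 equiv), CH2Cl2, 0 °C → rt; then 20, Pd(PPh3)4 (5 mol%), THF, rt
Reagents that add atoms: trimethylaluminium, C[Al](C)C
Why: Zirconium-catalysed syn-carboalumination (Negishi) of one terminus of the diyne used in excess gives the E-alkenylalane, which should cross-couple with the benzylic chloride under palladium catalysis with retention and so set the E-trisubstituted alkene.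

**Step 16**
Reactants: 16 iodide; 23 aryl enyne
Product: 24 (Z)-alkenyl pinacol boronate (boron on C14, cis to C12)
Conditions: B2pin2, CuCl (10 mol%), Xantphos (11 mol%), LiOt-Bu, DMA, 25 °C
Reagents that add atoms: bis(pinacolato)diboron, CC1(C)OB(OC1(C)C)B1OC(C)(C)C(C)(C)O1
Why: Copper-catalysed alkylboration of the terminal alkyne: syn-borylcupration puts boron on the terminal carbon and copper on C13, and the alkenylcopper is alkylated by the primary iodide with retention, so boron ends cis to C12.

**Step 17**
Reactants: 24 alkenyl boronate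
Product: 25 (Z)-alkenyl iodide (iodine on C14, cis to C12)
Conditions: 3 M aq. NaOH, then I2 (1.1 equiv), THF, 0 °C
Reagents that add atoms: iodine, II
Why: Iododeboronation of the alkenylboronate ate complex (Brown conditions) should proceed with retention, the boronate reacting with iodine much faster than the isolated alkenes.

**Step 18**
Reactants: 25 alkenyl iodide
Product: 28 sodium (Z)-enol sulfate with both phenols as TIPS ethers, via alkenyllithium 26 (not isolated), via lithium enolate 27 (not isolated)
Conditions: t-BuLi (2.1 equiv), Et2O/THF, −78 °C; LiOOt-Bu (from t-BuOOH, n-BuLi), −78 → 0 °C; SO3·NMe3 (4 equiv), DMF, 0 °C; aq. NaHCO3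
Reagents that add atoms: lithium tert-butyl peroxide, [Li+].CC(C)(C)O[O-]; sulfur trioxide–trimethylamine complex, C[N+](C)(C)S(=O)(=O)[O-]; sodium hydrogen carbonate, [Na+].OC([O-])=O
Why: Iodine–lithium exchange gives the configurationally stable alkenyllithium, lithium tert-butyl peroxide oxidises it to the aldehyde lithium enolate with retention (oxidation of organolithiums by lithium alkyl peroxides), and O-sulfation of the enolate by SO3·NMe3 should give the Z-enol sulfate.

**Step 19**
Reactants: 28 sodium enol sulfate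
Product: 30 target hydrogen sulfate, via tetrabutylammonium sulfate 29 (not isolated)
Conditions: TBAF/AcOH, THF, 0 °C, argon; then cold 0.1 M HCl to pH 2–3, rapid extraction (EtOAc/n-BuOH)
Reagents that add atoms: none
Why: Fluoride removes both aryl silyl ethers (desilylation), and brief cold acidification protonates the base-stable sulfate monoester.

**Compound list**

1 | propyne | CC#C | starting material
2 | cis-1,2-bis(4,4,5,5-tetramethyl-1,3,2-dioxaborolan-2-yl)prop-1-ene (boryl groups cis; E by CIP) | C/C(B1OC(C)(C)C(C)(C)O1)=C/B1OC(C)(C)C(C)(C)O1 | intermediate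
3 | allyl bromide | C=CCBr | starting material
4 | 2-[(2E)-hexa-2,5-dien-2-yl]-4,4,5,5-tetramethyl-1,3,2-dioxaborolane (boron cis to C4H2) | C=CC/C=C(/C)B1OC(C)(C)C(C)(C)O1 | intermediate
5 | 3-[(tert-butyldimethylsilyl)oxy]propanal | O=CCCO[Si](C)(C)C(C)(C)C | starting material
6 | ethyl (2E)-5-[(tert-butyldimethylsilyl)oxy]pent-2-enoate | CCOC(=O)/C=C/CCO[Si](C)(C)C(C)(C)C | intermediate
7 | ethyl (3R,4Z)-3-{2-[(tert-butyldimethylsilyl)oxy]ethyl}-4-methylocta-4,7-dienoate | CCOC(=O)C[C@@H](CCO[Si](C)(C)C(C)(C)C)/C(C)=C\CC=C | intermediate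
8 | (3R,4Z)-3-{2-[(tert-butyldimethylsilyl)oxy]ethyl}-4-methylocta-4,7-dienal | O=CC[C@@H](CCO[Si](C)(C)C(C)(C)C)/C(C)=C\CC=C | intermediate
9 | 3-methylbut-3-en-2-one | CC(=O)C(C)=C | starting material
10 | (3R,4Z,7E)-3-{2-[(tert-butyldimethylsilyl)oxy]ethyl}-4,8-dimethyl-9-oxodeca-4,7-dienal | O=CC[C@@H](CCO[Si](C)(C)C(C)(C)C)/C(C)=C\C/C=C(C)/C(C)=O | intermediate
11 | (3S,4Z,7E)-3-{2-[(tert-butyldimethylsilyl)oxy]ethyl}-4,8-dimethyl-2-methylidene-9-oxodeca-4,7-dienal | C=C(C=O)[C@@H](CCO[Si](C)(C)C(C)(C)C)/C(C)=C\C/C=C(C)/C(C)=O | intermediate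
12 | (3S,4Z,7E)-9-[(tert-butyldimethylsilyl)oxy]-3-{2-[(tert-butyldimethylsilyl)oxy]ethyl}-4,8-dimethyl-2-methylidenedeca-4,7,9-trienal (silyloxytriene) | C=C(C=O)[C@@H](CCO[Si](C)(C)C(C)(C)C)/C(C)=C\C/C=C(C)/C(O[Si](C)(C)C(C)(C)C)=C | intermediate
13 | Diels–Alder adduct: (5S,9S,10S)-3,12-bis[(tert-butyldimethylsilyl)oxy]-19-nor-13,14,15,16-tetranorlabda-3,7-dien-20-al (trans-fused; 5α-H, 9α-H, 10β-CHO) | CC1=CC[C@H]2C(C)=C(O[Si](C)(C)C(C)(C)C)CC[C@]2(C=O)[C@H]1CCO[Si](C)(C)C(C)(C)C | intermediate
14 | (5R,9S,10S)-12-[(tert-butyldimethylsilyl)oxy]-3-oxo-13,14,15,16-tetranorlabd-7-en-20-al (5α-H, 9α-H, 10β-CHO) | CC1=CC[C@H]2C(C)(C)C(=O)CC[C@]2(C=O)[C@H]1CCO[Si](C)(C)C(C)(C)C | intermediate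
15 | (5S,9S,10S)-13,14,15,16-tetranorlabd-7-en-12-ol | CC1=CC[C@H]2C(C)(C)CCC[C@]2(C)[C@H]1CCO | intermediate
16 | (5S,9S,10S)-12-iodo-13,14,15,16-tetranorlabd-7-ene | CC1=CC[C@H]2C(C)(C)CCC[C@]2(C)[C@H]1CCI | intermediate
17 | 2,5-dihydroxybenzaldehyde | O=Cc1cc(O)ccc1O | starting material
18 | 2,5-bis[(triisopropylsilyl)oxy]benzaldehyde | O=Cc1cc(O[Si](C(C)C)(C(C)C)C(C)C)ccc1O[Si](C(C)C)(C(C)C)C(C)C | intermediate
19 | {2,5-bis[(triisopropylsilyl)oxy]phenyl}methanol | OCc1cc(O[Si](C(C)C)(C(C)C)C(C)C)ccc1O[Si](C(C)C)(C(C)C)C(C)C | intermediate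
20 | 2-(chloromethyl)-1,4-bis[(triisopropylsilyl)oxy]benzene | ClCc1cc(O[Si](C(C)C)(C(C)C)C(C)C)ccc1O[Si](C(C)C)(C(C)C)C(C)C | intermediate
21 | hepta-1,6-diyne | C#CCCCC#C | starting material
22 | dimethyl[(1E)-2-methyloct-1-en-7-yn-1-yl]alumane | C#CCCC/C(C)=C/[Al](C)C | intermediate
23 | 2-[(2E)-3-methyloct-2-en-7-yn-1-yl]-1,4-bis[(triisopropylsilyl)oxy]benzene | C#CCCC/C(C)=C/Cc1cc(O[Si](C(C)C)(C(C)C)C(C)C)ccc1O[Si](C(C)C)(C(C)C)C(C)C | intermediate
24 | (Z)-alkenyl pinacol boronate: boron on C14 cis to C12; C13 carries the (5S,9S,10S)-tetranorlabd-7-en-12-yl arm and the (4E)-4-methyl-6-aryl-hex-4-enyl arm (aryl = 2,5-bis(TIPS-oxy)phenyl) | CC1=CC[C@H]2C(C)(C)CCC[C@]2(C)[C@H]1CC/C(=C\B1OC(C)(C)C(C)(C)O1)CCC/C(C)=C/Cc1cc(O[Si](C(C)C)(C(C)C)C(C)C)ccc1O[Si](C(C)C)(C(C)C)C(C)C | intermediate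
25 | (Z)-alkenyl iodide corresponding to 24 (iodine on C14, cis to C12) | CC1=CC[C@H]2C(C)(C)CCC[C@]2(C)[C@H]1CC/C(=C\I)CCC/C(C)=C/Cc1cc(O[Si](C(C)C)(C(C)C)C(C)C)ccc1O[Si](C(C)C)(C(C)C)C(C)C | intermediate
26 | (Z)-alkenyllithium corresponding to 25 | CC1=CC[C@H]2C(C)(C)CCC[C@]2(C)[C@H]1CC/C(=C\[Li])CCC/C(C)=C/Cc1cc(O[Si](C(C)C)(C(C)C)C(C)C)ccc1O[Si](C(C)C)(C(C)C)C(C)C | intermediate
27 | lithium (Z)-enolate (O–Li on C14, oxygen cis to C12) | CC1=CC[C@H]2C(C)(C)CCC[C@]2(C)[C@H]1CC/C(=C\O[Li])CCC/C(C)=C/Cc1cc(O[Si](C(C)C)(C(C)C)C(C)C)ccc1O[Si](C(C)C)(C(C)C)C(C)C | intermediate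
28 | sodium (Z)-enol sulfate, both phenols as triisopropylsilyl ethers | CC1=CC[C@H]2C(C)(C)CCC[C@]2(C)[C@H]1CC/C(=C\OS(=O)(=O)[O-])CCC/C(C)=C/Cc1cc(O[Si](C(C)C)(C(C)C)C(C)C)ccc1O[Si](C(C)C)(C(C)C)C(C)C.[Na+] | intermediate
29 | tetrabutylammonium salt of the target sulfate (free hydroquinone) | CC1=CC[C@H]2C(C)(C)CCC[C@]2(C)[C@H]1CC/C(=C\OS(=O)(=O)[O-])CCC/C(C)=C/Cc1cc(O)ccc1O.CCCC[N+](CCCC)(CCCC)CCCC | intermediate
30 | target: (Z)-enol hydrogen sulfate of the (5S,9S,10S)-labd-7-ene-type hydroquinone | CC1=CC[C@H]2C(C)(C)CCC[C@]2(C)[C@H]1CC/C(=C\OS(=O)(=O)O)CCC/C(C)=C/Cc1cc(O)ccc1O | target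

**Step count.** 19 steps in total. Longest linear sequence: 14 steps (1, 2, 4–11, 16–19).

**Steps most likely to fail**

Step 8. The cycloaddition may show incomplete endo preference or attack the wrong face relative to C9, because the C11/C8-methyl contact competes with the inside-hydrogen rotamer. The silyl triflate may also trigger aldol oligomerisation of the silyloxydiene with the enal, or silylation may occur at C6. The fallback sets out from 11 and comes back at 14, replacing steps 8 and 9. Compound 11 is deprotonated at the ketone methyl with LiN(SiMe3)2 in THF at −78 °C to give the cross-conjugated lithium dienolate F1. This should close by an intramolecular double Michael addition (anion-accelerated [4+2] of the Ihara–Fukumoto type), which forms the same C1–C2 and C5–C10 bonds at low temperature. Lithium bridging the dienolate oxygen and the formyl oxygen holds the formyl group endo. The resulting bicyclic lithium enolate F2 is methylated at C4 in the same flask with MeI/DMPU to give 14.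

Step 18. Oxygen transfer to the alkenyllithium may be incomplete, adventitious protonation may cost the enol oxygen or its geometry, and the aggregated lithium enolate may react sluggishly or at carbon with the SO3 complex. The fallback sets out from 25 and comes back at 28. The alkenyllithium 26 is oxidised with bis(trimethylsilyl) peroxide to the trimethylsilyl (Z)-enol ether F3, which is isolated so that its geometry can be checked. MeLi regenerates the lithium enolate 27, which is O-sulfonylated with 2,2,2-trichloroethyl chlorosulfate to the enol trichloroethyl sulfate F4, a protected sulfate diester. Zinc and ammonium formate in MeOH remove the trichloroethyl group, and sodium exchange gives 28.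

Step 16. Alkoxide may eliminate the iodide, the borylcopper adduct may be protonated before alkylation (giving the simple hydroboration product), or borylcupration may take the wrong regiochemistry. The fallback sets out from 16 and comes back at 25, replacing steps 16 and 17. Iodide 16 is converted with magnesium in Et2O into the Grignard reagent F5 and then with CuBr·SMe2 into the alkylcopper reagent. Syn-carbocupration of the terminal alkyne 23 (Normant, Et2O/Me2S, −25 °C) gives the alkenylcopper F6, with copper on C14 cis to C12. Iodinolysis with I2 gives 25 with retention.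

**Further compounds**

F1 | step 8 | lithium dienolate of 11 (O–Li on C3, diene C2=C3–C4=C5) | C=C(C=O)[C@@H](CCO[Si](C)(C)C(C)(C)C)/C(C)=C\C/C=C(C)/C(O[Li])=C
F2 | step 8 | bicyclic lithium enolate (O–Li on C3, C3=C4; otherwise as 13) | CC1=CC[C@H]2C(C)=C(O[Li])CC[C@]2(C=O)[C@H]1CCO[Si](C)(C)C(C)(C)C
F3 | step 18 | trimethylsilyl (Z)-enol ether corresponding to 27 | CC1=CC[C@H]2C(C)(C)CCC[C@]2(C)[C@H]1CC/C(=C\O[Si](C)(C)C)CCC/C(C)=C/Cc1cc(O[Si](C(C)C)(C(C)C)C(C)C)ccc1O[Si](C(C)C)(C(C)C)C(C)C
F4 | step 18 | (Z)-enol 2,2,2-trichloroethyl sulfate, both phenols as triisopropylsilyl ethers | CC1=CC[C@H]2C(C)(C)CCC[C@]2(C)[C@H]1CC/C(=C\OS(=O)(=O)OCC(Cl)(Cl)Cl)CCC/C(C)=C/Cc1cc(O[Si](C(C)C)(C(C)C)C(C)C)ccc1O[Si](C(C)C)(C(C)C)C(C)C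
F5 | step 16 | Grignard reagent from 16 (iodomagnesium on C12) | CC1=CC[C@H]2C(C)(C)CCC[C@]2(C)[C@H]1CC[Mg]I
F6 | step 16 | (Z)-alkenylcopper (copper on C14, cis to C12) | CC1=CC[C@H]2C(C)(C)CCC[C@]2(C)[C@H]1CC/C(=C\[Cu])CCC/C(C)=C/Cc1cc(O[Si](C(C)C)(C(C)C)C(C)C)ccc1O[Si](C(C)C)(C(C)C)C(C)C
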